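The γ-butyrolactone (ring O1, carbonyl C2, alkylidene carbon C3, carbinol C4, C5 bearing the alkenyl group) is cut at O1–C5 and at C2–C3, which turns its O1–C2(=O) unit into carbon dioxide and leaves an open chain with a vinylic C3 and an allylic C5. The key step exploits this pattern: in one pot a (Z)-vinyl iodide at C3 is lithiated beside the C4 alkoxide and carboxylated with CO2, and the new carboxylate displaces a syn-configured allylic chloride at C5 with inversion (5-exo-tet). The precursor carries the whole side chain as a bis-silyl ether together with C3–I, C4–OH and C5–Cl, both stereocentres coming from one asymmetric chloroallylboration; cross-metathesis then completes the isobutenyl group.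

Key step: step 9

Remark: borane reagents made from (+)-Ipc2BOMe or (+)-Ipc2BCl are assumed to add to the Re face of an aldehyde, as the parent B-allyl reagent of this series does; the configurations drawn in steps 4 and 8 and in the fallbacks rest on this. TBS = tert-butyldimethylsilyl, TES = triethylsilyl, Ipc = isopinocampheyl.

Step 1
Reactants: 1 geraniol
Product: 2 geranyl TBS ether
Conditions: TBSCl, imidazole, DMF, 0 °C to rt
Reagents that add atoms: tert-butyldimethylsilyl chloride, CC(C)(C)[Si](C)(C)Cl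
Why: Imidazole-promoted silylation of the primary allylic alcohol protects C1–OH for the organometallic steps; no stereocentre is involved.

Step 2
Reactants: 2 geranyl TBS ether
Product: 3 (2E,6E)-8-(TBS-oxy)-2,6-dimethylocta-2,6-dien-1-ol
Conditions: SeO2 (cat.), t-BuOOH, salicylic acid (cat.), CH2Cl2, rt
Reagents that add atoms: tert-butyl hydroperoxide, CC(C)(C)OO
Why: Catalytic SeO2 allylic oxidation (ene reaction, then [2,3]-sigmatropic shift) should select the (E)-methyl of the electron-richer terminal alkene and leave the alkene next to the silyloxy group untouched.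

Step 3
Reactants: 3 allylic alcohol
Product: 4 (2E,6E)-8-(TBS-oxy)-2,6-dimethylocta-2,6-dienal
Conditions: TEMPO (cat.), PhI(OAc)2, CH2Cl2, rt
Reagents that add atoms: none
Why: Oxoammonium (TEMPO) oxidation takes the allylic alcohol to the (E)-enal without touching the silyl ether or the alkenes.

Step 4
Reactants: 4 enal
Product: 6 (4R,5E,9E)-11-(TBS-oxy)-5,9-dimethylundeca-1,5,9-trien-4-ol, via O-diisopinocampheylboryl ether 5 (not isolated)
Conditions: (+)-Ipc2BOMe, allylMgBr, Et2O, −78 °C; then NaOH, H2O2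
Reagents that add atoms: allylmagnesium bromide, C=CC[Mg]Br
Why: Brown allylation through a chair Zimmerman–Traxler transition state; the (+)-Ipc2B reagent should add to the Re face of the enal carbonyl and set the (R)-carbinol, and the oxidative work-up cleaves the borinate.

Step 5
Reactants: 6 homoallylic alcohol
Product: 7 (4R,5E,9E)-4,11-bis(TBS-oxy)-5,9-dimethylundeca-1,5,9-triene
Conditions: TBSOTf, 2,6-lutidine, CH2Cl2, −78 to 0 °C
Reagents that add atoms: tert-butyldimethylsilyl triflate, CC(C)(C)[Si](C)(C)OS(=O)(=O)C(F)(F)F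
Why: Silyl triflate silylation of the hindered allylic alcohol; it prevents oxa-Michael closure of the later δ-hydroxy enal and lets both silyl ethers fall together at the end.

Step 6
Reactants: 7 terminal alkene
Product: 8 (2E,5R,6E,10E)-5,12-bis(TBS-oxy)-6,10-dimethyldodeca-2,6,10-trienal
Conditions: crotonaldehyde (excess), second-generation Hoveyda–Grubbs catalyst RuCl2(SIMes)(=CH-C6H4-2-OiPr) (cat.), CH2Cl2, 40 °C
Reagents that add atoms: (E)-crotonaldehyde, C/C=C/C=O
Why: Olefin cross-metathesis of the only monosubstituted alkene with excess crotonaldehyde should give the (E)-enal; the trisubstituted alkenes do not engage.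

Step 7
Reactants: 8 enal
Product: 9 (2Z,5R,6E,10E)-5,12-bis(TBS-oxy)-2-iodo-6,10-dimethyldodeca-2,6,10-trienal
Conditions: I2, DMAP (cat.), K2CO3, THF/H2O, rt
Reagents that add atoms: iodine, II
Why: Amine-catalysed α-iodination of an enal (Baylis–Hillman-type addition, iodination, elimination) should give the (Z)-2-iodoenal, with iodine cis to the chain CH2, which is the geometry the lactone alkylidene needs.

Step 8
Reactants: 9 (Z)-2-iodoenal
Product: 11 (3S,4R,5Z,8R,9E,13E)-8,15-bis(TBS-oxy)-3-chloro-5-iodo-9,13-dimethylpentadeca-1,5,9,13-tetraen-4-ol, via O-diisopinocampheylboryl ether 10 (not isolated)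
Conditions: allyl chloride, LiN(c-C6H11)2, (+)-Ipc2BOMe, Et2O, −95 °C; BF3·OEt2; then 9, −95 °C; HOCH2CH2NH2 work-up
Reagents that add atoms: allyl chloride, C=CCCl
Why: (Z)-γ-Chloroallylboration: the chair transition state of the (Z)-γ-chloroallyl-B(Ipc)2 reagent should give the syn-chlorohydrin (Z-geometry gives syn) with Re-face attack under Ipc control, setting C4 and C5 in one event; ethanolamine frees the alcohol without a base strong enough to close the epoxide.

Step 9
Reactants: 11 syn-chlorohydrin vinyl iodide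
Product: 14 (3Z,4S,5R)-5-ethenyl-4-hydroxy-3-alkylidene-oxolan-2-one bis-TBS ether, via dilithio alkoxide-vinyllithium 12 (not isolated), via lithium chlorohydroxy carboxylate 13 (not isolated)
Conditions: MeLi, then t-BuLi, THF, −78 °C; CO2, −78 to 0 °C; then H2O, NaHCO3, DMF, 45 °C
Reagents that add atoms: carbon dioxide, O=C=O
Why: MeLi turns the C4 hydroxyl into its lithium alkoxide, t-BuLi then exchanges the C3 iodide with retention of the (Z)-geometry (the adjacent alkoxide is no leaving group, so the vinyllithium cannot eliminate to an allene), the vinyllithium adds to CO2 to make C2–C3, and after the aqueous hydrogen carbonate quench the carboxylate displaces chloride at C5 to make O1–C5. The closest known reaction types are the carboxylation of 2-lithioallyl alkoxides to α-alkylidene-β-hydroxy acids and the lactonisation of γ-halo carboxylates. The lactone ring closes in the 5-exo-tet mode, the carboxylate oxygen attacking the secondary allylic C5–Cl carbon. C5 is set by stereospecific SN2 inversion of the (S)-chloride, so the syn-chlorohydrin becomes the 4,5-trans lactone, while C4 and the side-chain carbinol are untouched and the alkylidene geometry is that of the vinyl iodide. The step needs the carboxylate, not the C4 oxygen, to attack C5 (an epoxide formed first would lead to the cis-lactone by double inversion), and the quench secures this by protonating the alkoxide and hydrolysing its CO2 adduct while the carboxylate stays anionic. SN2' attack is excluded because it would need a seven-membered ring, and the unsubstituted vinyl group keeps the chloride from ionising, which is why the isobutenyl methyls are added only afterwards.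

Step 10
Reactants: 14 vinyl lactone
Product: 15 (3Z,4S,5R)-4-hydroxy-5-(2-methylprop-1-enyl)-3-alkylidene-oxolan-2-one bis-TBS ether
Conditions: 2-methyl-2-butene (excess), second-generation Grubbs catalyst RuCl2(SIMes)(PCy3)(=CHPh) (cat.), CH2Cl2, 35 °C
Reagents that add atoms: 2-methyl-2-butene, CC=C(C)C
Why: Olefin cross-metathesis with 2-methyl-2-butene should convert the terminal vinyl into the isobutenyl group; the trisubstituted chain alkenes and the electron-poor alkylidene are far less reactive and no stereocentre is touched.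

Step 11
Reactants: 15 bis-TBS lactone
Product: 16 target, (3Z,4S,5R)-3-[(3R,4E,8E)-3,10-dihydroxy-4,8-dimethyldeca-4,8-dienylidene]-4-hydroxy-5-(2-methylprop-1-enyl)oxolan-2-one
Conditions: HF·pyridine, pyridine, THF, 0 °C to rt
Reagents that add atoms: none
Why: Buffered fluoride desilylation should remove both TBS ethers without acyl migration, elimination or ionisation of the allylic C5–O bond of the lactone.

Compound list
1 | geraniol, (2E)-3,7-dimethylocta-2,6-dien-1-ol | CC(C)=CCC/C(C)=C/CO | starting material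
2 | (2E)-1-[(tert-butyldimethylsilyl)oxy]-3,7-dimethylocta-2,6-diene | CC(C)=CCC/C(C)=C/CO[Si](C)(C)C(C)(C)C | intermediate
3 | (2E,6E)-8-[(tert-butyldimethylsilyl)oxy]-2,6-dimethylocta-2,6-dien-1-ol | OC/C(C)=C/CC/C(C)=C/CO[Si](C)(C)C(C)(C)C | intermediate
4 | (2E,6E)-8-[(tert-butyldimethylsilyl)oxy]-2,6-dimethylocta-2,6-dienal | O=C/C(C)=C/CC/C(C)=C/CO[Si](C)(C)C(C)(C)C | intermediate
5 | O-diisopinocampheylboryl ether of 6 (not isolated) | C=CC[C@@H](OB([C@H]1C[C@H]2C[C@@H]([C@@H]1C)C2(C)C)[C@H]1C[C@H]2C[C@@H]([C@@H]1C)C2(C)C)/C(C)=C/CC/C(C)=C/CO[Si](C)(C)C(C)(C)C | intermediate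
6 | (4R,5E,9E)-11-[(tert-butyldimethylsilyl)oxy]-5,9-dimethylundeca-1,5,9-trien-4-ol | C=CC[C@@H](O)/C(C)=C/CC/C(C)=C/CO[Si](C)(C)C(C)(C)C | intermediate
7 | (4R,5E,9E)-4,11-bis[(tert-butyldimethylsilyl)oxy]-5,9-dimethylundeca-1,5,9-triene | C=CC[C@@H](O[Si](C)(C)C(C)(C)C)/C(C)=C/CC/C(C)=C/CO[Si](C)(C)C(C)(C)C | intermediate
8 | (2E,5R,6E,10E)-5,12-bis[(tert-butyldimethylsilyl)oxy]-6,10-dimethyldodeca-2,6,10-trienal | O=C/C=C/C[C@@H](O[Si](C)(C)C(C)(C)C)/C(C)=C/CC/C(C)=C/CO[Si](C)(C)C(C)(C)C | intermediate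
9 | (2Z,5R,6E,10E)-5,12-bis[(tert-butyldimethylsilyl)oxy]-2-iodo-6,10-dimethyldodeca-2,6,10-trienal | O=C/C(I)=C/C[C@@H](O[Si](C)(C)C(C)(C)C)/C(C)=C/CC/C(C)=C/CO[Si](C)(C)C(C)(C)C | intermediate
10 | O-diisopinocampheylboryl ether of 11 (not isolated) | C=C[C@H](Cl)[C@@H](OB([C@H]1C[C@H]2C[C@@H]([C@@H]1C)C2(C)C)[C@H]1C[C@H]2C[C@@H]([C@@H]1C)C2(C)C)/C(I)=C/C[C@@H](O[Si](C)(C)C(C)(C)C)/C(C)=C/CC/C(C)=C/CO[Si](C)(C)C(C)(C)C | intermediate
11 | (3S,4R,5Z,8R,9E,13E)-8,15-bis[(tert-butyldimethylsilyl)oxy]-3-chloro-5-iodo-9,13-dimethylpentadeca-1,5,9,13-tetraen-4-ol | C=C[C@H](Cl)[C@@H](O)/C(I)=C/C[C@@H](O[Si](C)(C)C(C)(C)C)/C(C)=C/CC/C(C)=C/CO[Si](C)(C)C(C)(C)C | intermediate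
12 | dilithio species from 11: lithium alkoxide at the carbinol, lithium in place of iodine with retention (not isolated) | C=C[C@H](Cl)[C@@H](O[Li])/C([Li])=C/C[C@@H](O[Si](C)(C)C(C)(C)C)/C(C)=C/CC/C(C)=C/CO[Si](C)(C)C(C)(C)C | intermediate
13 | lithium (2Z,3S,4S)-2-[(3R,4E,8E)-3,10-bis[(tert-butyldimethylsilyl)oxy]-4,8-dimethyldeca-4,8-dienylidene]-4-chloro-3-hydroxyhex-5-enoate (not isolated) | [Li+].C=C[C@H](Cl)[C@@H](O)/C(C([O-])=O)=C/C[C@@H](O[Si](C)(C)C(C)(C)C)/C(C)=C/CC/C(C)=C/CO[Si](C)(C)C(C)(C)C | intermediate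
14 | (3Z,4S,5R)-3-[(3R,4E,8E)-3,10-bis[(tert-butyldimethylsilyl)oxy]-4,8-dimethyldeca-4,8-dienylidene]-5-ethenyl-4-hydroxyoxolan-2-one | C=C[C@H]1OC(=O)/C(=C\C[C@@H](O[Si](C)(C)C(C)(C)C)/C(C)=C/CC/C(C)=C/CO[Si](C)(C)C(C)(C)C)[C@@H]1O | intermediate
15 | (3Z,4S,5R)-3-[(3R,4E,8E)-3,10-bis[(tert-butyldimethylsilyl)oxy]-4,8-dimethyldeca-4,8-dienylidene]-4-hydroxy-5-(2-methylprop-1-enyl)oxolan-2-one | CC(C)=C[C@H]1OC(=O)/C(=C\C[C@@H](O[Si](C)(C)C(C)(C)C)/C(C)=C/CC/C(C)=C/CO[Si](C)(C)C(C)(C)C)[C@@H]1O | intermediate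
16 | (3Z,4S,5R)-3-[(3R,4E,8E)-3,10-dihydroxy-4,8-dimethyldeca-4,8-dienylidene]-4-hydroxy-5-(2-methylprop-1-enyl)oxolan-2-one | CC(C)=C[C@H]1OC(=O)/C(=C\C[C@@H](O)/C(C)=C/CC/C(C)=C/CO)[C@@H]1O | target

Total step count: 11. Longest linear sequence: 11 steps, from geraniol.

Steps most likely to fail

Step 9 (key step). The vinyllithium may close onto the γ-chloride (1,3-elimination to an alkylidenecyclopropane) before CO2 arrives. Alternatively, the C4 alkoxide or its CO2 adduct may attack C5 ahead of the carboxylate (epoxide or cyclic carbonate formation), which would erode the 4,5-trans relationship. The fallback gives up carbon dioxide and the chloride and closes the ring in the classical acyl–oxygen sense. It sets out from iodoenal 9 and comes back at lactone 14. (E)-γ-Silylallylboration with the reagent made from allyl(diisopropylamino)dimethylsilane, n-BuLi/TMEDA, (+)-Ipc2BOMe and BF3·OEt2 (Et2O, −78 °C) should give the anti-β-hydroxy allylsilane F1, held as its boron alkoxide. Tamao oxidation in the work-up (KF, KHCO3, H2O2) should convert it with retention into the anti-diol F2. Carbonylative lactonisation of F2 (PdCl2(PPh3)2 cat., CO 1 atm, Et3N, THF, 50 °C), in which only the C5 hydroxyl can form a five-membered ring, should deliver 14.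

Step 8. The cold α-chloroallyl anion or the chloroallylborane may decompose or isomerise from Z to E before addition, and facial control on the α-iodinated enal may be lower than on simple aldehydes, so that C4/C5 diastereomers form. The fallback sets the two centres by an auxiliary-controlled aldol instead; it sets out from iodoenal 9 and comes back at chlorohydrin 11. The dibutylboron enolate of (R)-4-benzyl-3-(chloroacetyl)oxazolidin-2-one (Bu2BOTf, i-Pr2NEt, CH2Cl2, −78 °C) should give the Evans syn-aldol adduct F3. Transamination (MeONHMe·HCl, AlMe3) gives the Weinreb amide F4, and silylation (TESOTf, 2,6-lutidine) gives its triethylsilyl ether F5. DIBAL reduction (−78 °C) gives the α-chloro aldehyde F6, and Wittig methylenation (Ph3P=CH2, THF, −78 °C) gives the triethylsilyl ether F7 of the chlorohydrin. PPTS in MeOH then removes the triethylsilyl group to give 11.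

Step 7. Vinylogous β-elimination of the δ-silyloxy group through the dienolate, or incomplete E/Z control when the amine adduct eliminates, may consume the enal or give isomer mixtures. The fallback builds the iodoalkene from an alkyne; it sets out from aldehyde 4 and comes back at iodoenal 9. Propargylation with B-allenyldiisopinocampheylborane (from (+)-Ipc2BCl and allenylmagnesium bromide, Et2O, −78 °C; NaOH, H2O2) should give the (R)-homopropargylic alcohol F8, and TBSOTf/2,6-lutidine gives the bis-silyl ether F9. Deprotonation with n-BuLi and addition to paraformaldehyde gives the propargylic alcohol F10. Hydroxyl-directed trans-hydrostannation ([Cp*RuCl]4 cat., Bu3SnH, CH2Cl2) should give the (Z)-2-stannyl allylic alcohol F11 with tin next to the carbinol. Iododestannylation (I2, CH2Cl2, 0 °C) gives the (Z)-2-iodo allylic alcohol F12, and MnO2 oxidation gives 9.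

Further compounds
F1 | step 9 | anti-β-hydroxy allylsilane, (3R,4R)-3-[(diisopropylamino)dimethylsilyl] analogue of 11 with silicon in place of chlorine | C=C[C@@H]([Si](C)(C)N(C(C)C)C(C)C)[C@@H](O)/C(I)=C/C[C@@H](O[Si](C)(C)C(C)(C)C)/C(C)=C/CC/C(C)=C/CO[Si](C)(C)C(C)(C)C
F2 | step 9 | (3R,4R,5Z,8R,9E,13E)-8,15-bis[(tert-butyldimethylsilyl)oxy]-5-iodo-9,13-dimethylpentadeca-1,5,9,13-tetraene-3,4-diol (anti-diol) | C=C[C@@H](O)[C@@H](O)/C(I)=C/C[C@@H](O[Si](C)(C)C(C)(C)C)/C(C)=C/CC/C(C)=C/CO[Si](C)(C)C(C)(C)C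
F3 | step 8 | Evans syn-aldol adduct, (R)-4-benzyl-3-(syn-2-chloro-3-hydroxyacyl)oxazolidin-2-one | O=C([C@H](Cl)[C@@H](O)/C(I)=C/C[C@@H](O[Si](C)(C)C(C)(C)C)/C(C)=C/CC/C(C)=C/CO[Si](C)(C)C(C)(C)C)N1[C@H](Cc2ccccc2)COC1=O
F4 | step 8 | syn-2-chloro-3-hydroxy Weinreb amide | CON(C)C(=O)[C@H](Cl)[C@@H](O)/C(I)=C/C[C@@H](O[Si](C)(C)C(C)(C)C)/C(C)=C/CC/C(C)=C/CO[Si](C)(C)C(C)(C)C
F5 | step 8 | triethylsilyl ether of F4 | CON(C)C(=O)[C@H](Cl)[C@@H](O[Si](CC)(CC)CC)/C(I)=C/C[C@@H](O[Si](C)(C)C(C)(C)C)/C(C)=C/CC/C(C)=C/CO[Si](C)(C)C(C)(C)C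
F6 | step 8 | syn-2-chloro-3-(triethylsilyloxy) aldehyde | O=C[C@H](Cl)[C@@H](O[Si](CC)(CC)CC)/C(I)=C/C[C@@H](O[Si](C)(C)C(C)(C)C)/C(C)=C/CC/C(C)=C/CO[Si](C)(C)C(C)(C)C
F7 | step 8 | triethylsilyl ether of chlorohydrin 11 | C=C[C@H](Cl)[C@@H](O[Si](CC)(CC)CC)/C(I)=C/C[C@@H](O[Si](C)(C)C(C)(C)C)/C(C)=C/CC/C(C)=C/CO[Si](C)(C)C(C)(C)C
F8 | step 7 | (4R,5E,9E)-11-[(tert-butyldimethylsilyl)oxy]-5,9-dimethylundeca-5,9-dien-1-yn-4-ol | C#CC[C@@H](O)/C(C)=C/CC/C(C)=C/CO[Si](C)(C)C(C)(C)C
F9 | step 7 | (4R,5E,9E)-4,11-bis[(tert-butyldimethylsilyl)oxy]-5,9-dimethylundeca-5,9-dien-1-yne | C#CC[C@@H](O[Si](C)(C)C(C)(C)C)/C(C)=C/CC/C(C)=C/CO[Si](C)(C)C(C)(C)C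
F10 | step 7 | (5R,6E,10E)-5,12-bis[(tert-butyldimethylsilyl)oxy]-6,10-dimethyldodeca-6,10-dien-2-yn-1-ol | OCC#CC[C@@H](O[Si](C)(C)C(C)(C)C)/C(C)=C/CC/C(C)=C/CO[Si](C)(C)C(C)(C)C
F11 | step 7 | (2Z,5R,6E,10E)-5,12-bis[(tert-butyldimethylsilyl)oxy]-6,10-dimethyl-2-(tributylstannyl)dodeca-2,6,10-trien-1-ol | OC/C([Sn](CCCC)(CCCC)CCCC)=C/C[C@@H](O[Si](C)(C)C(C)(C)C)/C(C)=C/CC/C(C)=C/CO[Si](C)(C)C(C)(C)C
F12 | step 7 | (2Z,5R,6E,10E)-5,12-bis[(tert-butyldimethylsilyl)oxy]-2-iodo-6,10-dimethyldodeca-2,6,10-trien-1-ol | OC/C(I)=C/C[C@@H](O[Si](C)(C)C(C)(C)C)/C(C)=C/CC/C(C)=C/CO[Si](C)(C)C(C)(C)C
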